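The route rests on cutting ring bond C2–C3, between the side-chain-bearing CH (C2) and the gem-dimethyl carbon (C3). Without it, ring carbons C1–C6, their three methyls and the first side-chain carbon are an open geraniol skeleton; the rest is farnesol attached through C12. The key step, an iron-hydride hydrogen-atom-transfer 6-exo-dig cyclization of a geraniol-derived enynyl phenyl sulfone (tertiary propargylic alcohol carrying the C1 stereocentre, trisubstituted alkene), forms the cyclohexane, quaternary C3 and an exocyclic vinyl sulfone at C2 in one operation. Hydroxyl-directed reduction then sets C2, and the sulfone joins the ring to a 12-bromofarnesyl silyl ether.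

Key step: step 6

Remark: ring atoms are numbered C1 (C(CH3)OH), C2 (CH carrying the chain), C3 (C(CH3)2) and C4–C6 (CH2); lithium and aluminium salts that are only deprotonated or metalated forms of a numbered compound are made and used in situ under the number of that compound; the alkene geometry of 9 and the configuration at the sulfonyl-bearing carbon of 15 are left as mixtures because both disappear later.

Step 1
Reactants: 1 geraniol
Product: 2 (2S,3S)-2,3-epoxygeraniol
Conditions: Ti(OiPr)4 (5 mol%), L-(+)-diethyl tartrate (7 mol%), t-BuOOH (1.5 equiv, in decane), 4 Å MS, CH2Cl2, −20 °C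
Reagents that add atoms: tert-butyl hydroperoxide, CC(C)(C)OO
Why: Katsuki–Sharpless asymmetric epoxidation: the complex formed from Ti(OiPr)4 and L-(+)-diethyl tartrate binds the allylic alcohol and the hydroperoxide and delivers oxygen to a single face of the 2,3-alkene, which sets both epoxide carbons (2S,3S; the carbon bearing CH3 is the future C1) and leaves the remote 6,7-alkene untouched.

Step 2
Reactants: 2 (2S,3S)-2,3-epoxygeraniol
Product: 3 (2R,3S)-1-chloro-2,3-epoxy-3,7-dimethyloct-6-ene (epoxygeranyl chloride)
Conditions: PPh3, CCl4, NaHCO3, reflux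
Reagents that add atoms: carbon tetrachloride, ClC(Cl)(Cl)Cl
Why: Appel chlorination: the alkoxyphosphonium salt of the primary alcohol is displaced by chloride at CH2 (SN2) under NaHCO3-buffered conditions that do not open the trisubstituted epoxide, so both stereocentres are carried over unchanged (the descriptor of the epoxide CH becomes R only because chlorine changes the priorities).

Step 3
Reactants: 3 (2R,3S)-1-chloro-2,3-epoxy-3,7-dimethyloct-6-ene
Product: 5 (S)-3,7-dimethyloct-6-en-1-yn-3-ol, via lithium chlorodienolate 4 (not isolated)
Conditions: n-BuLi (3.2 equiv), THF, −78 °C to rt; then H2O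
Reagents that add atoms: none
Why: Base-induced double elimination of a 2,3-epoxy chloride to a propargylic alcohol: lithiation at CH2Cl opens the epoxide by β-elimination to chlorodienolate 4, a second equivalent of base removes HCl to give the alkyne and a third deprotonates it, while the C–O bond of the tertiary carbinol carbon is never broken, so its configuration is retained (S).

Step 4
Reactants: 5 (S)-3,7-dimethyloct-6-en-1-yn-3-ol
Product: 6 (S)-3,7-dimethyl-1-(phenylsulfanyl)oct-6-en-1-yn-3-ol
Conditions: n-BuLi (2.1 equiv), THF, −78 °C; PhSSPh (1.1 equiv), −78 to 0 °C; then H2O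
Reagents that add atoms: diphenyl disulfide, c1ccc(cc1)SSc1ccccc1
Why: Sulfenylation of a lithium acetylide: after double deprotonation (OH and alkyne C–H) the acetylide carbon attacks the S–S bond of diphenyl disulfide, whereas the hindered tertiary lithium alkoxide does not react.

Step 5
Reactants: 6 (S)-3,7-dimethyl-1-(phenylsulfanyl)oct-6-en-1-yn-3-ol
Product: 8 (S)-3,7-dimethyl-1-(phenylsulfonyl)oct-6-en-1-yn-3-ol, via alkynyl sulfoxide 7 (not isolated)
Conditions: 30% aq. H2O2 (4 equiv), (NH4)6Mo7O24·4H2O (10 mol%), EtOH, 0 °C to rt
Reagents that add atoms: hydrogen peroxide, OO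
Why: Molybdate-catalysed peroxide oxidation of a sulfide through sulfoxide 7 to the sulfone: the peroxomolybdate oxidises sulfur much faster than it epoxidises the unactivated trisubstituted alkene, which a peracid would not spare, and the stereocentre is not involved.

Step 6
Reactants: 8 (S)-3,7-dimethyl-1-(phenylsulfonyl)oct-6-en-1-yn-3-ol
Product: 9 (S)-1,3,3-trimethyl-2-[(phenylsulfonyl)methylidene]cyclohexan-1-ol (E/Z mixture)
Conditions: Fe(acac)3 (50 mol%), PhSiH3 (2.5 equiv), EtOH/(CH2OH)2 (5:1), 0.02 M, Ar, 60 °C
Reagents that add atoms: none
Why: Fe(acac)3 and PhSiH3 in ethanol give an iron hydride that transfers a hydrogen atom to the CH terminus of the electron-rich trisubstituted alkene; the nucleophilic tertiary radical at the future C3 adds to the alkyne carbon remote from sulfur (future C2), and the α-sulfonyl vinyl radical is quenched by hydrogen abstraction from ethanol or silane or by capture by divalent iron and protonation, which returns trivalent iron. The closest known reaction type is the iron-hydride hydrogen-atom-transfer reductive coupling of unactivated alkenes with electron-poor acceptors in its intramolecular form (intramolecular Giese reaction), here with an alkynyl instead of an alkenyl sulfone as acceptor. The only ring, the cyclohexane, closes in the 6-exo-dig mode through the C2–C3 bond, the sulfonyl-bearing carbon remaining exocyclic. No stereocentre is formed, because C3 carries two methyl groups and C2 leaves the step sp2-hybridised, and C1 is a spectator whose configuration is untouched; the alkene geometry is irrelevant because step 7 converges both isomers. The step needs chemoselective hydrogen-atom transfer, secured by the contrast between the electron-rich alkene and the electron-poor alkyne, and 6-exo regioselectivity, secured by ring size, by the polarisation of the triple bond by the sulfonyl group and by the fact that 7-endo attack at the sulfur-bearing carbon could only fragment to an impossible cycloheptyne. The fully substituted carbinol carbon C1 folds the chain (Thorpe–Ingold effect), and the early transition state of radical addition to an sp carbon tolerates bond formation between a tertiary centre and a carbon next to a quaternary one, where a polar alkylation would fail.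

Step 7
Reactants: 9 (S)-1,3,3-trimethyl-2-[(phenylsulfonyl)methylidene]cyclohexan-1-ol
Product: 10 (1S,2S)-1,3,3-trimethyl-2-[(phenylsulfonyl)methyl]cyclohexan-1-ol (ring fragment)
Conditions: LiAlH4 (2 equiv), THF, 0 °C to rt; then H2O, aq. NaOH
Reagents that add atoms: none
Why: Alkoxide-directed conjugate hydride reduction of a vinyl sulfone: LiAlH4 first forms the C1 alkoxyaluminate, which delivers hydride intramolecularly to the β-carbon C2 on the face of the C1 oxygen (as in the LiAlH4 reduction of allylic and propargylic alcohols), so that H at C2 ends cis to OH and CH2SO2Ph trans to OH and cis to the C1 methyl (2S), both alkene isomers giving the same product after protonation of the sulfonyl-stabilised carbanion, and the alkene cannot escape by isomerisation because C1 and C3 carry no hydrogen.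

Step 8
Reactants: 11 (2E,6E)-farnesol
Product: 12 (2E,6E)-farnesyl tert-butyldimethylsilyl ether
Conditions: TBSCl, imidazole, DMF, 0 °C to rt
Reagents that add atoms: tert-butyldimethylsilyl chloride, CC(C)(C)[Si](C)(C)Cl
Why: Silylation of a primary allylic alcohol with a silyl chloride and imidazole, the tert-butyldimethylsilyl ether being chosen because it should survive allylic oxidation, organolithium base and sodium amalgam and is removed at the end by fluoride.

Step 9
Reactants: 12 (2E,6E)-farnesyl tert-butyldimethylsilyl ether
Product: 13 (2E,6E,10E)-12-[(tert-butyldimethylsilyl)oxy]-2,6,10-trimethyldodeca-2,6,10-trien-1-ol (12-hydroxyfarnesyl silyl ether)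
Conditions: SeO2 (0.2 equiv), salicylic acid (0.1 equiv), t-BuOOH (70% aq., 3 equiv), CH2Cl2, 0 °C to rt, stopped at partial conversion
Reagents that add atoms: selenium dioxide, O=[Se]=O (oxygen donor, regenerated); tert-butyl hydroperoxide, CC(C)(C)OO (terminal oxidant)
Why: Riley-type allylic oxidation with catalytic SeO2 and tert-butyl hydroperoxide (ene reaction, then [2,3]-sigmatropic shift): the terminal trisubstituted alkene is the most accessible and the 2,3-alkene is deactivated by the allylic silyloxy group, oxidation occurs at the methyl group trans to the chain and so gives the 10E allylic alcohol, and stopping at partial conversion with recycling of 12 limits over-oxidation to the enal.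

Step 10
Reactants: 13 (2E,6E,10E)-12-[(tert-butyldimethylsilyl)oxy]-2,6,10-trimethyldodeca-2,6,10-trien-1-ol
Product: 14 tert-butyl{[(2E,6E,10E)-12-bromo-3,7,11-trimethyldodeca-2,6,10-trien-1-yl]oxy}dimethylsilane (chain fragment)
Conditions: CBr4, PPh3, CH2Cl2, −20 to 0 °C
Reagents that add atoms: carbon tetrabromide, BrC(Br)(Br)Br
Why: Appel bromination of a primary allylic alcohol: displacement of the alkoxyphosphonium group by bromide at the primary carbon (SN2) under neutral conditions keeps the silyl ether and the E geometry and avoids allylic transposition.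

Step 11
Reactants: 10 (1S,2S)-1,3,3-trimethyl-2-[(phenylsulfonyl)methyl]cyclohexan-1-ol; 14 tert-butyl{[(2E,6E,10E)-12-bromo-3,7,11-trimethyldodeca-2,6,10-trien-1-yl]oxy}dimethylsilane
Product: 15 (1S,2S)-2-[(3E,7E,11E)-13-[(tert-butyldimethylsilyl)oxy]-3,7,11-trimethyl-1-(phenylsulfonyl)trideca-3,7,11-trien-1-yl]-1,3,3-trimethylcyclohexan-1-ol (both epimers at the sulfonyl-bearing carbon)
Conditions: 10, n-BuLi (2.1 equiv), THF/DMPU, −78 to −40 °C; then 14, −78 to −20 °C; then H2O
Reagents that add atoms: none
Why: Alkylation of an α-sulfonyl carbanion: two equivalents of n-BuLi generate the lithium alkoxide and the sulfonyl-stabilised carbanion, the carbon of which attacks the unhindered primary allylic bromide by SN2 while the crowded tertiary alkoxide stays inert, the new sulfonyl-bearing stereocentre being formed without control but removed in step 12 and C1 and C2 being untouched.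

Step 12
Reactants: 15 coupled hydroxy sulfone silyl ether
Product: 16 (1S,2S)-2-[(3E,7E,11E)-13-[(tert-butyldimethylsilyl)oxy]-3,7,11-trimethyltrideca-3,7,11-trien-1-yl]-1,3,3-trimethylcyclohexan-1-ol
Conditions: Na(Hg) (6% Na), Na2HPO4, MeOH/THF, −20 to 0 °C
Reagents that add atoms: none
Why: Reductive desulfonylation with sodium amalgam in buffered methanol (electron transfer, loss of benzenesulfinate, protonation): the sulfone is homoallylic and γ to the hydroxyl, so neither allylic transposition nor Julia-type elimination is possible, and the silyl ether, the tertiary alcohol and the three E alkenes are inert.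

Step 13
Reactants: 16 silyl ether of the target
Product: 17 preluffariellolide A
Conditions: Bu4NF, THF, 0 °C to rt
Reagents that add atoms: none
Why: Fluoride-induced cleavage of the Si–O bond of the primary allylic silyl ether, which leaves the tertiary alcohol, both ring stereocentres and the three E alkenes unchanged and gives the target.

Compound list

1 | geraniol | CC(C)=CCC/C(C)=C/CO | starting material
2 | (2S,3S)-2,3-epoxygeraniol | CC(C)=CCC[C@]1(C)O[C@H]1CO | intermediate
3 | (2R,3S)-1-chloro-2,3-epoxy-3,7-dimethyloct-6-ene | CC(C)=CCC[C@]1(C)O[C@H]1CCl | intermediate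
4 | lithium (S)-1-chloro-3,7-dimethylocta-1,6-dien-3-olate (alkene geometry open) | CC(C)=CCC[C@](C)([O-])C=CCl.[Li+] | intermediate (not isolated)
5 | (S)-3,7-dimethyloct-6-en-1-yn-3-ol | CC(C)=CCC[C@](C#C)(C)O | intermediate
6 | (S)-3,7-dimethyl-1-(phenylsulfanyl)oct-6-en-1-yn-3-ol | CC(C)=CCC[C@](C#CSc1ccccc1)(C)O | intermediate
7 | (S)-3,7-dimethyl-1-(phenylsulfinyl)oct-6-en-1-yn-3-ol (both configurations at sulfur) | CC(C)=CCC[C@](C#CS(=O)c1ccccc1)(C)O | intermediate (not isolated)
8 | (S)-3,7-dimethyl-1-(phenylsulfonyl)oct-6-en-1-yn-3-ol | CC(C)=CCC[C@](C#CS(=O)(=O)c1ccccc1)(C)O | intermediate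
9 | (S)-1,3,3-trimethyl-2-[(phenylsulfonyl)methylidene]cyclohexan-1-ol (E/Z mixture) | C[C@]1(O)CCCC(C)(C)C1=CS(=O)(=O)c2ccccc2 | intermediate
10 | (1S,2S)-1,3,3-trimethyl-2-[(phenylsulfonyl)methyl]cyclohexan-1-ol | C[C@]1(O)CCCC(C)(C)[C@@H]1CS(=O)(=O)c2ccccc2 | intermediate
11 | (2E,6E)-farnesol | CC(C)=CCC/C(C)=C/CC/C(C)=C/CO | starting material
12 | (2E,6E)-farnesyl tert-butyldimethylsilyl ether | CC(C)=CCC/C(C)=C/CC/C(C)=C/CO[Si](C)(C)C(C)(C)C | intermediate
13 | (2E,6E,10E)-12-[(tert-butyldimethylsilyl)oxy]-2,6,10-trimethyldodeca-2,6,10-trien-1-ol | OC/C(C)=C/CC/C(C)=C/CC/C(C)=C/CO[Si](C)(C)C(C)(C)C | intermediate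
14 | tert-butyl{[(2E,6E,10E)-12-bromo-3,7,11-trimethyldodeca-2,6,10-trien-1-yl]oxy}dimethylsilane | BrC/C(C)=C/CC/C(C)=C/CC/C(C)=C/CO[Si](C)(C)C(C)(C)C | intermediate
15 | (1S,2S)-2-[(3E,7E,11E)-13-[(tert-butyldimethylsilyl)oxy]-3,7,11-trimethyl-1-(phenylsulfonyl)trideca-3,7,11-trien-1-yl]-1,3,3-trimethylcyclohexan-1-ol (epimers at the sulfonyl-bearing carbon) | C[C@]1(O)CCCC(C)(C)[C@@H]1C(C/C(C)=C/CC/C(C)=C/CC/C(C)=C/CO[Si](C)(C)C(C)(C)C)S(=O)(=O)c2ccccc2 | intermediate
16 | (1S,2S)-2-[(3E,7E,11E)-13-[(tert-butyldimethylsilyl)oxy]-3,7,11-trimethyltrideca-3,7,11-trien-1-yl]-1,3,3-trimethylcyclohexan-1-ol | C/C(=C\CO[Si](C)(C)C(C)(C)C)CC/C=C(\C)CC/C=C(\C)CC[C@H]1C(C)(C)CCC[C@]1(C)O | intermediate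
17 | preluffariellolide A, (1S,2S)-2-[(3E,7E,11E)-13-hydroxy-3,7,11-trimethyltrideca-3,7,11-trien-1-yl]-1,3,3-trimethylcyclohexan-1-ol | C/C(=C\CO)CC/C=C(\C)CC/C=C(\C)CC[C@H]1C(C)(C)CCC[C@]1(C)O | target

Total step count: 13.
Longest linear sequence: 10 steps from geraniol (steps 1–7 and 11–13); the farnesol branch contributes steps 8–10.

Steps most likely to fail

Step 6. The tertiary radical may be quenched (net reduction or hydration of the alkene) before it closes slowly on the crowded alkyne carbon, or the hydride source may attack the alkynyl sulfone directly. The fallback generates the same radical by halogen abstraction, where slow addition of the hydride lengthens the radical lifetime. From 8, anhydrous HBr in CH2Cl2 at −40 °C should add in the Markovnikov sense to the trisubstituted alkene only, since the propargylic carbinol cannot ionise next to the electron-poor alkyne, to give (S)-7-bromo-3,7-dimethyl-1-(phenylsulfonyl)oct-1-yn-3-ol F1. Bu3SnH added by syringe pump with AIBN in benzene at 80 °C (tin hydride radical cyclization, 6-exo-dig) should then give the vinyl sulfone, and the route is rejoined at 9.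

Step 7. Facial selectivity may be poor if hydride from a second aluminate arrives on the open face away from the oxygen, or the reduction may stall at the crowded β-carbon. The fallback replaces hydride addition by catalytic hydroxyl-directed hydrogenation: 9 with H2 and [Ir(cod)(PCy3)(py)]PF6 in CH2Cl2, where the neutral C1 hydroxyl binds the cationic iridium and both hydrogens are added from its face. This leads from 9 directly to 10 and makes no new compound, F0.

Step 11. C-alkylation of the aggregated, crowded dianion may be slow, so that the bromide is lost to elimination or to halogen–lithium exchange and Wurtz-type coupling. The fallback uses a protected monoanion. From 10, Me3SiCl and imidazole in DMF should give trimethyl{[(1S,2S)-1,3,3-trimethyl-2-[(phenylsulfonyl)methyl]cyclohexyl]oxy}silane F2. One equivalent of n-BuLi in THF/DMPU at −78 °C followed by 14 should give the 1-O-trimethylsilyl ether of the coupled sulfone silyl ether F3. K2CO3 in MeOH should then remove only the trimethylsilyl group, and the route is rejoined at 15.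

Further compounds

F1 | step 6 | (S)-7-bromo-3,7-dimethyl-1-(phenylsulfonyl)oct-1-yn-3-ol | CC(C)(Br)CCC[C@](C#CS(=O)(=O)c1ccccc1)(C)O
F0 | step 7 | none | none
F2 | step 11 | trimethyl{[(1S,2S)-1,3,3-trimethyl-2-[(phenylsulfonyl)methyl]cyclohexyl]oxy}silane | C[C@]1(O[Si](C)(C)C)CCCC(C)(C)[C@@H]1CS(=O)(=O)c2ccccc2
F3 | step 11 | 1-O-trimethylsilyl ether of the coupled sulfone silyl ether (epimers at the sulfonyl-bearing carbon) | C[C@]1(O[Si](C)(C)C)CCCC(C)(C)[C@@H]1C(C/C(C)=C/CC/C(C)=C/CC/C(C)=C/CO[Si](C)(C)C(C)(C)C)S(=O)(=O)c2ccccc2
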